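**Retrosynthetic overview**
1. The plan rests on ring C. C4'–Br stands beside the gem-dimethyl carbon C3', the tertiary C1'–O lies 1,4 to it, and C8–O is vicinal to C1'. This is the pattern left by a prenyl bromonium ion, a 1,1-disubstituted alkene (C1'=C2') and an oxygen nucleophile carried on C8.
2. Last cut: C2'–C3' and C1'–O, back to a bromochloride allylic tert-butyl carbonate. The bromochloride comes from the prenyl alkene by Shi epoxidation, bromide attack at C4' and chloride at C3'.
3. C8–C1' and C1–C8 are cut by boronic ester homologation of a C1 boronate, whose chiral diol sets C8. C2–O is inverted afterwards.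
4. C1–B and the trans fusion (C7a–H) come from hydroboration of a C1=C7a alkene. The C7 carbinol comes from an enedione and C4–Br from the C4 alcohol.
5. Ring order: ring A is bought (2-methylcyclohexane-1,3-dione, then desymmetrised). Ring B closes by aldol condensation. Ring C and the carbonate ring close together at the end.

Key step: step 22

Labels: ring B = C1 (side-chain carbon), C2 (CH–O), C3, C3a (C–Me), C7a (CH). Ring A = C3a, C4 (CHBr), C5, C6, C7 (C(Me)–O), C7a. C8 = linker carbinol. Ring C = C1' (C–O), C2', C3' (CMe2), C4' (CHBr), C5', C6'. The lower face is the face of the C3a methyl group and the upper face is the opposite one. In the target C7a–H, C8 and C2–O are upper, and C7–O and C4–Br are lower.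

Assumption: the facial senses quoted for the oxazaborolidine, for (+)-pinanediol and for the fructose-derived ketone are those of their standard models; should one be reversed on these substrates, the mirror-image reagent would be used.

Step 1
Reactants: 1 2-methylcyclohexane-1,3-dione; 2 allyl bromide
Product: 3 2-allyl-2-methylcyclohexane-1,3-dione
Conditions: NaOH (1 M aq), rt
Reagents that add atoms: none
Why: C-alkylation of the 1,3-diketone enolate with an allylic halide gives the still prochiral quaternary carbon (future C3a) that carries its methyl group and the three-carbon chain C3–C2–C1.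

Step 2
Reactants: 3 2-allyl-2-methylcyclohexane-1,3-dione
Product: 4 (2R,3R)-2-allyl-3-hydroxy-2-methylcyclohexan-1-one
Conditions: (3aS)-1-methyl-3,3-diphenyltetrahydro-1H,3H-pyrrolo[1,2-c][1,3,2]oxazaborole (20 mol %), catecholborane, toluene, −78 °C
Reagents that add atoms: none
Why: Corey–Bakshi–Shibata reduction run as a desymmetrisation: the catalyst treats the quaternary carbon as the large substituent and should give the (R)-carbinol, and it should take the carbonyl group it can reach anti to the longer allyl chain, so one event sets C3a and places the C4 oxygen cis to the allyl group (the later axial, upper position).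

Step 3
Reactants: 4 (2R,3R)-2-allyl-3-hydroxy-2-methylcyclohexan-1-one
Product: 5 (2R,3R)-2-allyl-3-(tert-butyldimethylsilyloxy)-2-methylcyclohexan-1-one
Conditions: t-BuMe2SiOTf, 2,6-lutidine, CH2Cl2, 0 °C
Reagents that add atoms: tert-butyldimethylsilyl triflate, CC(C)(C)[Si](C)(C)OS(=O)(=O)C(F)(F)F
Why: Silyl ether formation with the reactive triflate copes with the neopentyl hydroxyl group and blocks retro-aldol opening of the β-hydroxy ketone under the base of step 5.

Step 4
Reactants: 5 (2R,3R)-2-allyl-3-(tert-butyldimethylsilyloxy)-2-methylcyclohexan-1-one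
Product: 6 (2R,3R)-3-(tert-butyldimethylsilyloxy)-2-methyl-2-(2-oxopropyl)cyclohexan-1-one
Conditions: PdCl2 (10 mol %), CuCl, O2 (1 atm), DMF–H2O, rt
Reagents that add atoms: water, O
Why: Wacker–Tsuji oxidation converts the terminal alkene with Markovnikov selectivity into the methyl ketone (C2 carbonyl, C1 methyl) and leaves ketone and silyl ether alone.

Step 5
Reactants: 6 (2R,3R)-3-(tert-butyldimethylsilyloxy)-2-methyl-2-(2-oxopropyl)cyclohexan-1-one
Product: 7 (3aS,4R)-4-(tert-butyldimethylsilyloxy)-3a-methyl-3,3a,4,5,6,7-hexahydro-2H-inden-2-one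
Conditions: KOH, MeOH, 60 °C
Reagents that add atoms: none
Why: Intramolecular aldol condensation: the methyl carbon C1 adds to the ring ketone C7a in a five-membered closure of ring B, and loss of water drains the reversible aldol modes into the conjugated enone with no stereocentre touched.

Step 6
Reactants: 7 (3aS,4R)-4-(tert-butyldimethylsilyloxy)-3a-methyl-3,3a,4,5,6,7-hexahydro-2H-inden-2-one
Product: 8 (3aS,4R)-4-hydroxy-3a-methyl-3,3a,4,5,6,7-hexahydro-2H-inden-2-one
Conditions: HF (48 % aq), MeCN, rt
Reagents that add atoms: none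
Why: Acidic fluoride desilylation frees the C4 hydroxyl group without the base that could trigger vinylogous retro-aldol cleavage.

Step 7
Reactants: 8 (3aS,4R)-4-hydroxy-3a-methyl-3,3a,4,5,6,7-hexahydro-2H-inden-2-one
Product: 9 (3aS,4S)-4-bromo-3a-methyl-3,3a,4,5,6,7-hexahydro-2H-inden-2-one
Conditions: CBr4, PPh3, toluene, 80 °C
Reagents that add atoms: carbon tetrabromide, BrC(Br)(Br)Br
Why: Appel reaction: bromide displaces the oxyphosphonium group from the rear (SN2), which turns the pseudo-axial upper C4–O into the equatorial lower C4–Br of the target, a conversion known for neopentylic cyclohexanols of halogenated terpenoids although elimination competes.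

Step 8
Reactants: 9 (3aS,4S)-4-bromo-3a-methyl-3,3a,4,5,6,7-hexahydro-2H-inden-2-one
Product: 10 (3aS,4S)-4-bromo-3a-methyl-3,3a,4,5-tetrahydro-2H-indene-2,7(6H)-dione
Conditions: Pd(OH)2/C (5 mol %), t-BuOOH, K2CO3, CH2Cl2, rt
Reagents that add atoms: tert-butyl hydroperoxide, CC(C)(C)OO
Why: Palladium-catalysed γ-oxidation of an enone with tert-butyl hydroperoxide to the 1,4-enedione can act only at C7, because the other γ-carbon C3a is quaternary.

Step 9
Reactants: 10 (3aS,4S)-4-bromo-3a-methyl-3,3a,4,5-tetrahydro-2H-indene-2,7(6H)-dione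
Product: 11 (2S,3aS,4S)-4-bromo-2-hydroxy-3a-methyl-2,3,3a,4,5,6-hexahydro-7H-inden-7-one
Conditions: NaBH4 (1 equiv), CeCl3·7H2O, MeOH, −78 °C
Reagents that add atoms: none
Why: Luche 1,2-reduction should pick the flat, open cyclopentenone carbonyl C2 over C7, whose axial trajectory is closed by the syn C3a methyl group, and hydride should come from the upper face, so the C2 hydroxyl group is lower (it is inverted in step 18).

Step 10
Reactants: 11 (2S,3aS,4S)-4-bromo-2-hydroxy-3a-methyl-2,3,3a,4,5,6-hexahydro-7H-inden-7-one
Product: 12 (2S,3aS,4S,7R)-4-bromo-3a,7-dimethyl-3,3a,4,5,6,7-hexahydro-2H-indene-2,7-diol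
Conditions: MeLi, CeCl3, THF, −78 °C
Reagents that add atoms: methyllithium, [Li]C
Why: Organocerium 1,2-addition avoids enolisation and conjugate addition, and the methyl group should enter C7 from the upper face, away from the pseudo-axial C3a methyl group, which leaves the tertiary oxygen lower (axial) as in the target.

Step 11
Reactants: 12 (2S,3aS,4S,7R)-4-bromo-3a,7-dimethyl-3,3a,4,5,6,7-hexahydro-2H-indene-2,7-diol
Product: 13 bis(triethylsilyl) ether of 12 (C2–OSiEt3 and C7–OSiEt3, both lower)
Conditions: Et3SiOTf, 2,6-lutidine, CH2Cl2, −78 to 0 °C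
Reagents that add atoms: triethylsilyl triflate, CC[Si](CC)(CC)OS(=O)(=O)C(F)(F)F
Why: Double silylation with the triflate masks both allylic alcohols for the borane and organolithium steps, keeps the C7 oxygen covered during the later chlorination and cyclisation, and puts more bulk on the lower face.

Step 12
Reactants: 13 bis(triethylsilyl) ether of 12
Product: 15 (+)-pinanediol ester of the C1 boronic acid (boron upper at C1; C7a–H upper; trans-hydrindane), via alkylborane 14 (not isolated)
Conditions: BH3·SMe2, THF, 0 °C to rt; then (+)-pinanediol, rt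
Reagents that add atoms: borane–dimethyl sulfide, [BH3-][S+](C)C; (+)-pinanediol, O[C@@H]1C[C@@H]2C[C@H]([C@@]1(O)C)C2(C)C
Why: Hydroboration is a syn addition with boron on the less substituted C1, and with the C3a methyl, C2–O and C7–O groups all lower it should come from above, as it does with steroidal 14-enes, so C7a–H (trans fusion) and C1–B are both set upper and the diol traps the hindered monoalkylborane as a stable ester.

Step 13
Reactants: 15 (+)-pinanediol ester of the C1 boronic acid
Product: 16 (S)-α-chloro boronic ester (C8 carries Cl, the boronate and the hydrindan-1-yl group)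
Conditions: CH2Cl2, n-BuLi, THF, −100 °C; 15; ZnCl2, −100 °C to rt
Reagents that add atoms: dichloromethane, ClCCl
Why: Matteson homologation: dichloromethyllithium adds to boron and C1 migrates with retention while one chloride leaves, with ZnCl2 and the (+)-pinanediol director selecting the (S)-α-chloro boronic ester at C8.

Step 14
Reactants: 17 6-methylhept-5-en-2-one
Product: 18 6-methylhept-5-en-2-one 2,4,6-triisopropylbenzenesulfonylhydrazone
Conditions: 2,4,6-(i-Pr)3C6H2SO2NHNH2, MeOH, cat. HCl, rt
Reagents that add atoms: 2,4,6-triisopropylbenzenesulfonyl hydrazide, CC(C)c1cc(C(C)C)c(S(=O)(=O)NN)c(C(C)C)c1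
Why: Acid-catalysed condensation gives the arenesulfonylhydrazone needed for the Shapiro reaction.

Step 15
Reactants: 16 (S)-α-chloro boronic ester; 18 sulfonylhydrazone
Product: 21 allylic alcohol (C8 R; C1'=C2'H2; prenyl end intact), via vinyllithium 19 (not isolated), via allylic boronate 20 (not isolated)
Conditions: 18, n-BuLi (2 equiv), THF, −78 to 0 °C; 16, −78 °C to rt; then H2O2, NaOH, 0 °C
Reagents that add atoms: hydrogen peroxide, OO
Why: Shapiro reaction of the methyl ketone hydrazone gives the less substituted vinyllithium, which adds to boron and displaces chloride from C8 by 1,2-migration with inversion (second half of the Matteson sequence), and peroxide oxidation replaces boron by oxygen with retention, so C8 comes out R under control of the diol and not of the crowded substrate.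

Step 16
Reactants: 21 allylic alcohol; 22 di-tert-butyl dicarbonate
Product: 23 C8 tert-butyl carbonate
Conditions: 4-(dimethylamino)pyridine, Et3N, CH2Cl2, rt
Reagents that add atoms: none
Why: Acyl-transfer catalysis converts the only free hydroxyl group into the tert-butyl carbonate that will end the cyclisation.

Step 17
Reactants: 23 C8 tert-butyl carbonate
Product: 24 C2 alcohol (C2–OH lower; C7–OSiEt3 kept)
Conditions: pyridinium p-toluenesulfonate, MeOH–CH2Cl2, 0 °C
Reagents that add atoms: none
Why: Mild acid methanolysis distinguishes the secondary C2 silyl ether from the far more hindered tertiary C7 silyl ether and does not touch the carbonate.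

Step 18
Reactants: 24 C2 alcohol
Product: 25 C2 4-nitrobenzoate (C2–O upper, cis to C8)
Conditions: 4-O2NC6H4CO2H, PPh3, i-PrO2CN=NCO2i-Pr, toluene, 0 °C to rt
Reagents that add atoms: 4-nitrobenzoic acid, O=C(O)c1ccc(cc1)[N+](=O)[O-]
Why: Mitsunobu reaction with the acidic 4-nitrobenzoic acid inverts C2 by SN2 attack from the open upper face, which gives the cis C1/C2 arrangement of the target and at once a poorly nucleophilic ester as protecting group.

Step 19
Reactants: 25 C2 4-nitrobenzoate
Product: 26 (4'R)-C3'–C4' epoxide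
Conditions: 1,2:4,5-di-O-isopropylidene-β-D-erythro-2,3-hexodiulo-2,6-pyranose (30 mol %), KHSO5 (as 2KHSO5·KHSO4·K2SO4), K2CO3, Bu4NHSO4, borate buffer, MeCN–CH2(OMe)2, 0 °C
Reagents that add atoms: potassium peroxymonosulfate, [K+].[O-]S(=O)(=O)OO
Why: Shi epoxidation is fastest at the electron-rich trisubstituted alkene and slow at the 1,1-disubstituted alkene deactivated by the allylic carbonate, and the D-fructose-derived ketone should give the (R)-epoxide at C4' by reagent control.

Step 20
Reactants: 26 (4'R)-epoxide
Product: 27 bromohydrin (C4' S bromide; C3' tertiary alcohol)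
Conditions: Li2NiBr4, THF, 0 °C to rt
Reagents that add atoms: dilithium tetrabromonickelate, [Li+].[Li+].[Ni+2].[Br-].[Br-].[Br-].[Br-]
Why: SN2 opening of the epoxide by the soft bromide of Li2NiBr4 goes to the less hindered secondary carbon with inversion, so C4' becomes the (S)-bromide and C3' keeps the tertiary hydroxyl group.

Step 21
Reactants: 27 bromohydrin
Product: 28 bromochloride allylic tert-butyl carbonate (C3'–Cl, C4' S bromide)
Conditions: Me2C=C(Cl)NMe2, CH2Cl2, 0 °C to rt
Reagents that add atoms: 1-chloro-N,N,2-trimethylprop-1-en-1-amine, CC(C)=C(Cl)N(C)C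
Why: Neutral chlorination of a tertiary alcohol with an α-chloroenamine: the activated oxygen leaves with help from the neighbouring bromine and chloride returns to the tertiary carbon C3', so C4' is not touched and carbonate, ester and silyl ether survive.

Step 22
Reactants: 28 bromochloride allylic tert-butyl carbonate
Product: 32 spiro cyclic carbonate (ring C closed; C1' R; C4' S), via bromonium ion 29 (not isolated), via tertiary cation 30 (not isolated), via dioxolanylium ion 31 (not isolated)
Conditions: (CF3)2CHOH (0.02 M), 2,6-di-tert-butylpyridine, 0 °C to rt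
Reagents that add atoms: none
Why: Proposed new method: in the strongly ionising and barely nucleophilic solvent the C4' bromine expels the tertiary chloride, so bromonium ion 29 forms with C4' unchanged, and the methylene carbon C2' opens it at the tertiary C3' from the rear through a chair that leaves bromine equatorial (6-endo closure of ring C) to give cation 30. The carbonyl oxygen of the C8 carbonate then adds to C1' (5-exo closure of the dioxolanone ring) and ion 31 loses isobutene and a proton to give 32. The closest known reactions are the enantiospecific solvolytic cyclisation of vicinal bromochlorides in this solvent and the ending of halonium-started polyene cyclisations by tert-butyl carbonates, but their union and capture beside a branched carbinol carbon are untested. C1', the only new stereocentre, is controlled by C8: oxygen can reach C1' only in rotamers about C1'–C8, and the one that lays the hydrindanyl group beside C6' (oxygen axial and cis to bromine, C8 equatorial, as in the target) is open, whereas the other forces that group against C2' and the C3' methyl groups. Because this puts oxygen on the alkene face that also binds C3', the step needs a stepwise course through 30 instead of concerted anti addition, and the steric mismatch just described together with the long life of cations in this solvent should secure it. Site selectivity rests on the substrate carrying no other free oxygen (C7 silyl ether, electron-poor C2 ester), on Markovnikov opening at C3', and on the hindered pyridine that takes up HCl before it can strip the carbonate.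

Step 23
Reactants: 32 spiro cyclic carbonate
Product: 33 C2,C8,C1'-triol with C7–OSiEt3
Conditions: K2CO3, MeOH, 0 °C to rt
Reagents that add atoms: none
Why: Base-catalysed transesterification with methanol opens the cyclic carbonate and cleaves the activated benzoate in one operation, and the C4' bromide is safe because it lies cis to the C1' alkoxide and cannot be attacked from the rear.

Step 24
Reactants: 33 triol with C7–OSiEt3
Product: 34 target CNP0144982.1
Conditions: HF·pyridine, THF, 0 °C to rt
Reagents that add atoms: none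
Why: Fluoride-driven desilylation under weakly acidic conditions frees the hindered tertiary C7 hydroxyl group without a base that could eliminate HBr, which gives the target.

**Compound list**
1 | 2-methylcyclohexane-1,3-dione | CC1C(=O)CCCC1=O | starting material
2 | allyl bromide | C=CCBr | starting material
3 | 2-allyl-2-methylcyclohexane-1,3-dione | C=CCC1(C)C(=O)CCCC1=O | intermediate
4 | (2R,3R)-2-allyl-3-hydroxy-2-methylcyclohexan-1-one | C=CC[C@]1(C)[C@H](O)CCCC1=O | intermediate
5 | (2R,3R)-2-allyl-3-(tert-butyldimethylsilyloxy)-2-methylcyclohexan-1-one | C=CC[C@]1(C)[C@H](O[Si](C)(C)C(C)(C)C)CCCC1=O | intermediate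
6 | (2R,3R)-3-(tert-butyldimethylsilyloxy)-2-methyl-2-(2-oxopropyl)cyclohexan-1-one | CC(=O)C[C@]1(C)[C@H](O[Si](C)(C)C(C)(C)C)CCCC1=O | intermediate
7 | (3aS,4R)-4-(tert-butyldimethylsilyloxy)-3a-methyl-3,3a,4,5,6,7-hexahydro-2H-inden-2-one | O=C1C[C@]2(C)[C@H](O[Si](C)(C)C(C)(C)C)CCCC2=C1 | intermediate
8 | (3aS,4R)-4-hydroxy-3a-methyl-3,3a,4,5,6,7-hexahydro-2H-inden-2-one | O=C1C[C@]2(C)[C@H](O)CCCC2=C1 | intermediate
9 | (3aS,4S)-4-bromo-3a-methyl-3,3a,4,5,6,7-hexahydro-2H-inden-2-one | O=C1C[C@]2(C)[C@@H](Br)CCCC2=C1 | intermediate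
10 | (3aS,4S)-4-bromo-3a-methyl-3,3a,4,5-tetrahydro-2H-indene-2,7(6H)-dione | O=C1C[C@]2(C)[C@@H](Br)CCC(=O)C2=C1 | intermediate
11 | (2S,3aS,4S)-4-bromo-2-hydroxy-3a-methyl-2,3,3a,4,5,6-hexahydro-7H-inden-7-one | O[C@H]1C[C@]2(C)[C@@H](Br)CCC(=O)C2=C1 | intermediate
12 | (2S,3aS,4S,7R)-4-bromo-3a,7-dimethyl-3,3a,4,5,6,7-hexahydro-2H-indene-2,7-diol | O[C@H]1C[C@]2(C)[C@@H](Br)CC[C@@](C)(O)C2=C1 | intermediate
13 | bis(triethylsilyl) ether of 12 | CC[Si](CC)(CC)O[C@H]1C[C@]2(C)[C@@H](Br)CC[C@@](C)(O[Si](CC)(CC)CC)C2=C1 | intermediate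
14 | C1 monoalkylborane of the trans-hydrindane (BH2 and C7a–H upper) | B[C@@H]1[C@@H](O[Si](CC)(CC)CC)C[C@]2(C)[C@@H](Br)CC[C@@](C)(O[Si](CC)(CC)CC)[C@@H]12 | intermediate
15 | (+)-pinanediol (1S,2S,3aS,4S,7R,7aS)-4-bromo-3a,7-dimethyl-2,7-bis(triethylsilyloxy)octahydroinden-1-ylboronate | B1(O[C@@H]2C[C@@H]3C[C@H]([C@@]2(O1)C)C3(C)C)[C@@H]4[C@@H](O[Si](CC)(CC)CC)C[C@]5(C)[C@@H](Br)CC[C@@](C)(O[Si](CC)(CC)CC)[C@@H]45 | intermediate
16 | (+)-pinanediol (S)-chloro(hydrindan-1-yl)methylboronate (C8 S) | B1(O[C@@H]2C[C@@H]3C[C@H]([C@@]2(O1)C)C3(C)C)[C@H](Cl)[C@@H]4[C@@H](O[Si](CC)(CC)CC)C[C@]5(C)[C@@H](Br)CC[C@@](C)(O[Si](CC)(CC)CC)[C@@H]45 | intermediate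
17 | 6-methylhept-5-en-2-one | CC(C)=CCCC(C)=O | starting material
18 | 6-methylhept-5-en-2-one 2,4,6-triisopropylbenzenesulfonylhydrazone | CC(C)=CCCC(C)=NNS(=O)(=O)c1c(C(C)C)cc(C(C)C)cc1C(C)C | intermediate
19 | 6-methylhepta-1,5-dien-2-yllithium | [Li]C(=C)CCC=C(C)C | intermediate
20 | allylic boronate (C8 carries boron, the dienyl group and the hydrindan-1-yl group) | B1(O[C@@H]2C[C@@H]3C[C@H]([C@@]2(O1)C)C3(C)C)[C@@H](C(=C)CCC=C(C)C)[C@@H]4[C@@H](O[Si](CC)(CC)CC)C[C@]5(C)[C@@H](Br)CC[C@@](C)(O[Si](CC)(CC)CC)[C@@H]45 | intermediate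
21 | allylic alcohol (C8 R, C2–OSiEt3 lower, C7–OSiEt3) | CC(C)=CCCC(=C)[C@H](O)[C@@H]1[C@@H](O[Si](CC)(CC)CC)C[C@]2(C)[C@@H](Br)CC[C@@](C)(O[Si](CC)(CC)CC)[C@@H]12 | intermediate
22 | di-tert-butyl dicarbonate | CC(C)(C)OC(=O)OC(=O)OC(C)(C)C | starting material
23 | C8 tert-butyl carbonate of 21 | CC(C)=CCCC(=C)[C@H](OC(=O)OC(C)(C)C)[C@@H]1[C@@H](O[Si](CC)(CC)CC)C[C@]2(C)[C@@H](Br)CC[C@@](C)(O[Si](CC)(CC)CC)[C@@H]12 | intermediate
24 | C2 alcohol (C2 S, hydroxyl lower) | CC(C)=CCCC(=C)[C@H](OC(=O)OC(C)(C)C)[C@@H]1[C@@H](O)C[C@]2(C)[C@@H](Br)CC[C@@](C)(O[Si](CC)(CC)CC)[C@@H]12 | intermediate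
25 | C2 4-nitrobenzoate (C2 R, oxygen upper) | CC(C)=CCCC(=C)[C@H](OC(=O)OC(C)(C)C)[C@@H]1[C@H](OC(=O)c3ccc(cc3)[N+](=O)[O-])C[C@]2(C)[C@@H](Br)CC[C@@](C)(O[Si](CC)(CC)CC)[C@@H]12 | intermediate
26 | (4'R)-C3'–C4' epoxide of 25 | CC1(C)O[C@@H]1CCC(=C)[C@H](OC(=O)OC(C)(C)C)[C@@H]2[C@H](OC(=O)c4ccc(cc4)[N+](=O)[O-])C[C@]3(C)[C@@H](Br)CC[C@@](C)(O[Si](CC)(CC)CC)[C@@H]23 | intermediate
27 | bromohydrin (C4' S bromide, C3' alcohol) | CC(C)(O)[C@@H](Br)CCC(=C)[C@H](OC(=O)OC(C)(C)C)[C@@H]2[C@H](OC(=O)c4ccc(cc4)[N+](=O)[O-])C[C@]3(C)[C@@H](Br)CC[C@@](C)(O[Si](CC)(CC)CC)[C@@H]23 | intermediate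
28 | bromochloride allylic tert-butyl carbonate (key-step precursor) | CC(C)(Cl)[C@@H](Br)CCC(=C)[C@H](OC(=O)OC(C)(C)C)[C@@H]2[C@H](OC(=O)c4ccc(cc4)[N+](=O)[O-])C[C@]3(C)[C@@H](Br)CC[C@@](C)(O[Si](CC)(CC)CC)[C@@H]23 | intermediate
29 | C3'–C4' bromonium chloride | CC1(C)[Br+][C@H]1CCC(=C)[C@H](OC(=O)OC(C)(C)C)[C@@H]2[C@H](OC(=O)c4ccc(cc4)[N+](=O)[O-])C[C@]3(C)[C@@H](Br)CC[C@@](C)(O[Si](CC)(CC)CC)[C@@H]23.[Cl-] | intermediate
30 | C1' tertiary cation (ring C closed) | CC1(C)C[C+]([C@H](OC(=O)OC(C)(C)C)[C@@H]2[C@H](OC(=O)c4ccc(cc4)[N+](=O)[O-])C[C@]3(C)[C@@H](Br)CC[C@@](C)(O[Si](CC)(CC)CC)[C@@H]23)CC[C@@H]1Br.[Cl-] | intermediate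
31 | 2-tert-butoxy-1,3-dioxolan-2-ylium ion | CC1(C)C[C@]4(OC(=[O+]C(C)(C)C)O[C@@H]4[C@@H]2[C@H](OC(=O)c5ccc(cc5)[N+](=O)[O-])C[C@]3(C)[C@@H](Br)CC[C@@](C)(O[Si](CC)(CC)CC)[C@@H]23)CC[C@@H]1Br.[Cl-] | intermediate
32 | spiro cyclic carbonate (key-step product; C1' R, C8 R, C4' S) | CC1(C)C[C@]4(OC(=O)O[C@@H]4[C@@H]2[C@H](OC(=O)c5ccc(cc5)[N+](=O)[O-])C[C@]3(C)[C@@H](Br)CC[C@@](C)(O[Si](CC)(CC)CC)[C@@H]23)CC[C@@H]1Br | intermediate
33 | C2,C8,C1'-triol with C7 triethylsilyl ether | CC1(C)C[C@@](O)([C@H](O)[C@@H]2[C@H](O)C[C@]3(C)[C@@H](Br)CC[C@@](C)(O[Si](CC)(CC)CC)[C@@H]23)CC[C@@H]1Br | intermediate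
34 | CNP0144982.1 | CC1(C)C[C@@](O)([C@H](O)[C@@H]2[C@H](O)C[C@]3(C)[C@@H](Br)CC[C@@](C)(O)[C@@H]23)CC[C@@H]1Br | target

Total step count: 24. Longest linear sequence: 23 (steps 1–13 and 15–24).

**Steps most likely to fail**

Step 22. Three things may go wrong.
- The C1' cation may lose a proton to C2' or C6' faster than the carbonate closes.
- The carbonate may close in concert with C–C bond formation on the opposite alkene face.
- Ionisation may be too slow beside the electron-poor alkene.

The fallback is the direct bromonium-induced polyene cyclisation, which is known with tert-butyl carbonates as the ending group. It sets out from diene carbonate 25, which is treated with Et2SBr·SbBrCl5 in nitromethane at −25 °C. The reagent should attack the trisubstituted alkene first and give 32 in one operation, so steps 19–21 fall away. The bromonium ion then forms on both alkene faces, so C4' is no longer reagent-controlled and 32 has to be separated from its ring C diastereomers. The route is rejoined at 32, and no new compound is made (F0).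

Step 7. Anti elimination of the activated axial oxygen with the axial C5 hydrogen, or a methyl shift from C3a, may outrun the hindered rear-side attack. The fallback separates activation from displacement. It sets out from 8, where Tf2O and pyridine at −20 °C should give the C4 triflate F1. Bu4NBr in toluene then displaces the triflate at or below room temperature. The much better leaving group and the absence of a bulky phosphonium group let the substitution run cold, where elimination is slower. The route is rejoined at 9.

Step 18. Crowding by the C1 side chain may stop formation or displacement of the oxyphosphonium ion, and elimination toward C3 may take over. The fallback sets out from 24, which is converted with Tf2O and pyridine into the C2 triflate F2. Caesium 4-nitrobenzoate with 18-crown-6 in toluene displaces it from the upper face with inversion. A small, preformed leaving group replaces the bulky phosphorus intermediate on the hindered lower face. The route is rejoined at 25.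

**Further compounds**
F0 | step 22 | none | none
F1 | step 7 | (3aS,4R)-3a-methyl-2-oxo-3,3a,4,5,6,7-hexahydro-2H-inden-4-yl triflate | O=C1C[C@]2(C)[C@H](OS(=O)(=O)C(F)(F)F)CCCC2=C1
F2 | step 18 | C2 triflate of 24 (oxygen lower) | CC(C)=CCCC(=C)[C@H](OC(=O)OC(C)(C)C)[C@@H]1[C@@H](OS(=O)(=O)C(F)(F)F)C[C@]2(C)[C@@H](Br)CC[C@@](C)(O[Si](CC)(CC)CC)[C@@H]12
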